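The lactam carbonyl at C1 of the isoquinoline ring, an unsubstituted methylene next to N in the target, is the handle. As an O-pivaloyl hydroxamate it directs metalation of the one free ortho C–H of the benzene ring (the future C4a; the other ortho carbon holds the C8 methoxy group). A chiral cyclopentadienyl rhodium catalyst then stitches propene gas across C4a and N of this achiral, open benzamide. This forms the C4–C4a and N–C3 bonds, the heterocycle and the C3 stereocentre in one operation, with the N–O bond as internal oxidant. The C5 bromine rides through for a Suzuki coupling with a naphthyl boronate made by an aryne/2-methoxyfuran Diels–Alder reaction; lactam reduction ends the route.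

Key step: step 5

Assumption: the biaryl axis, hindered by three ortho substituents, is a further stereogenic element that the drawn structure leaves open; the route fixes C3 as S and takes the axis as the mixture of atropisomers that the coupling delivers.

Step 1
Reactants: 1 3-bromo-5-methylanisole; 2 2-methoxyfuran
Product: 5 4,5-dimethoxy-7-methylnaphthalen-1-ol, via 3-methoxy-5-methylbenzyne 3 (not isolated), via epoxynaphthalene cycloadduct 4 (not isolated)
Conditions: LDA, excess 2, THF, −78 °C to rt; then aq HCl
Reagents that add atoms: none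
Why: LDA removes the proton between OMe and Br and loss of LiBr gives aryne 3, whose Diels–Alder reaction with 2-methoxyfuran should be steered by the polarisation of both partners (nucleophilic furan C5 to the aryne carbon meta to OMe), and the bridgehead ketal of 4 opens on acidic work-up to the 4-methoxy-1-naphthol (aryne generation, Diels–Alder reaction, ring-opening aromatisation).

Step 2
Reactants: 5 4,5-dimethoxy-7-methylnaphthalen-1-ol
Product: 6 4,5-dimethoxy-7-methylnaphthalen-1-yl trifluoromethanesulfonate
Conditions: Tf2O, pyridine, CH2Cl2, 0 °C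
Reagents that add atoms: trifluoromethanesulfonic anhydride, O=S(=O)(OS(=O)(=O)C(F)(F)F)C(F)(F)F
Why: O-sulfonylation of the only free hydroxyl group of the air-sensitive naphthol should be fast and clean (triflate formation).

Step 3
Reactants: 6 4,5-dimethoxy-7-methylnaphthalen-1-yl trifluoromethanesulfonate
Product: 7 2-(4,5-dimethoxy-7-methylnaphthalen-1-yl)-4,4,5,5-tetramethyl-1,3,2-dioxaborolane
Conditions: B2pin2, PdCl2(dppf) (3 mol %), KOAc, 1,4-dioxane, 80 °C
Reagents that add atoms: bis(pinacolato)diboron, CC1(C)OB(OC1(C)C)B1OC(C)(C)C(C)(C)O1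
Why: Aryl triflates undergo Miyaura borylation under these conditions, and the methyl ethers are inert.

Step 4
Reactants: 8 5-bromo-2,4-dimethoxybenzoic acid; 9 O-pivaloylhydroxylammonium trifluoromethanesulfonate
Product: 11 5-bromo-2,4-dimethoxy-N-(pivaloyloxy)benzamide, via 5-bromo-2,4-dimethoxybenzoyl chloride 10 (not isolated)
Conditions: (COCl)2, cat. DMF, CH2Cl2, rt; then 9, K2CO3, EtOAc/H2O, 0 °C
Reagents that add atoms: oxalyl chloride, O=C(Cl)C(=O)Cl (its chlorine is carried only by intermediate 10)
Why: Acid chloride formation followed by Schotten–Baumann N-acylation of the O-acyl hydroxylamine is the standard entry to O-pivaloyl benzhydroxamates.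

Step 5
Reactants: 11 5-bromo-2,4-dimethoxy-N-(pivaloyloxy)benzamide; 12 propene
Product: 13 (3S)-5-bromo-6,8-dimethoxy-3-methyl-3,4-dihydroisoquinolin-1(2H)-one
Conditions: [Rh(Cpx)(C2H4)2] (5 mol %; Cpx = chiral cyclopentadienyl C5H3 bridged by two CH2 groups to C2 and C2' of 3,3'-dimethoxy-1,1'-binaphthyl), (BzO)2 (5 mol %), propene (1 atm), EtOH, 23 °C
Reagents that add atoms: none
Why: The trivalent rhodium carboxylate formed from the monovalent rhodium precatalyst and dibenzoyl peroxide binds the deprotonated hydroxamate nitrogen and cleaves the only free ortho C–H (future C4a) by concerted metalation–deprotonation to a five-membered rhodacycle, the other ortho site being blocked by the methoxy group. Propene then inserts into the aryl–Rh bond with the aryl carbon going to the terminal CH2 (new C4–C4a bond) and rhodium to the methyl-bearing carbon, and C–N bond formation with cleavage of the N–O bond (internal oxidant) gives the N–C3 bond, pivalate and the active catalyst. The closest known reaction type is the rhodium-catalysed redox-neutral (4+2) annulation of O-pivaloyl benzhydroxamates with alkenes to 3,4-dihydroisoquinolones, in its enantioselective form with chiral cyclopentadienyl ligands. The six-membered lactam ring closes by C–N reductive elimination from a seven-membered rhodacycle, that is a formal (4+2) annulation of the C4a–C8a–C1–N unit with the C3=C4 alkene. The C3 stereocentre is set in the migratory insertion, where the binaphthyl wall of the ligand lets propene approach with one face only; the ligand enantiomer is chosen to give 3S, the antipode giving the mirror image. The step needs site selectivity (one ortho C–H only), regioselectivity for 3-methyl over 4-methyl (aryl to the unhindered alkene terminus, reinforced by the bulky ligand) and tolerance of the aryl bromide, which trivalent rhodium should not touch.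

Step 6
Reactants: 13 (3S)-5-bromo-6,8-dimethoxy-3-methyl-3,4-dihydroisoquinolin-1(2H)-one; 7 2-(4,5-dimethoxy-7-methylnaphthalen-1-yl)-4,4,5,5-tetramethyl-1,3,2-dioxaborolane
Product: 14 (3S)-5-(4,5-dimethoxy-7-methylnaphthalen-1-yl)-6,8-dimethoxy-3-methyl-3,4-dihydroisoquinolin-1(2H)-one
Conditions: Pd(OAc)2 (5 mol %), SPhos (10 mol %), K3PO4, toluene/H2O, 100 °C
Reagents that add atoms: none
Why: Suzuki–Miyaura coupling with a bulky dialkylbiarylphosphine should join the doubly ortho-substituted bromide and the 1-naphthyl boronate, the lactam N–H and the remote C3 centre being untouched; the axis is expected to form as a mixture of atropisomers.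

Step 7
Reactants: 14 (3S)-5-(4,5-dimethoxy-7-methylnaphthalen-1-yl)-6,8-dimethoxy-3-methyl-3,4-dihydroisoquinolin-1(2H)-one
Product: 15 (3S)-5-(4,5-dimethoxy-7-methylnaphthalen-1-yl)-6,8-dimethoxy-3-methyl-1,2,3,4-tetrahydroisoquinoline
Conditions: LiAlH4, THF, reflux; then H2O/aq NaOH work-up
Reagents that add atoms: none
Why: Hydride reduction of the secondary lactam to the amine turns C1 into the methylene of the target without touching the aryl ethers or the C3 centre, which is not alpha to the carbonyl (LiAlH4 amide reduction).

Compound list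
1 | 3-bromo-5-methylanisole (1-bromo-3-methoxy-5-methylbenzene) | COc1cc(C)cc(Br)c1 | starting material
2 | 2-methoxyfuran | COc1ccco1 | starting material
3 | 3-methoxy-5-methylbenzyne | COC1=CC(C)=CC#C1 | intermediate (not isolated)
4 | 1,8-dimethoxy-6-methyl-1,4-dihydro-1,4-epoxynaphthalene (racemic cycloadduct) | COc1cc(C)cc2C3C=CC(OC)(O3)c12 | intermediate (not isolated)
5 | 4,5-dimethoxy-7-methylnaphthalen-1-ol | COc1ccc(O)c2cc(C)cc(OC)c12 | intermediate
6 | 4,5-dimethoxy-7-methylnaphthalen-1-yl trifluoromethanesulfonate | COc1ccc(OS(=O)(=O)C(F)(F)F)c2cc(C)cc(OC)c12 | intermediate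
7 | 2-(4,5-dimethoxy-7-methylnaphthalen-1-yl)-4,4,5,5-tetramethyl-1,3,2-dioxaborolane | COc1ccc(B2OC(C)(C)C(C)(C)O2)c2cc(C)cc(OC)c12 | intermediate
8 | 5-bromo-2,4-dimethoxybenzoic acid | COc1cc(OC)c(C(=O)O)cc1Br | starting material
9 | O-pivaloylhydroxylammonium trifluoromethanesulfonate | CC(C)(C)C(=O)ON.OS(=O)(=O)C(F)(F)F | starting material
10 | 5-bromo-2,4-dimethoxybenzoyl chloride | COc1cc(OC)c(C(Cl)=O)cc1Br | intermediate (not isolated)
11 | 5-bromo-2,4-dimethoxy-N-(pivaloyloxy)benzamide | COc1cc(OC)c(C(=O)NOC(=O)C(C)(C)C)cc1Br | intermediate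
12 | propene | CC=C | starting material
13 | (3S)-5-bromo-6,8-dimethoxy-3-methyl-3,4-dihydroisoquinolin-1(2H)-one | COc1cc(OC)c(Br)c2c1C(=O)N[C@@H](C)C2 | intermediate
14 | (3S)-5-(4,5-dimethoxy-7-methylnaphthalen-1-yl)-6,8-dimethoxy-3-methyl-3,4-dihydroisoquinolin-1(2H)-one | COc1cc(OC)c(-c2ccc(OC)c3c(OC)cc(C)cc23)c2c1C(=O)N[C@@H](C)C2 | intermediate
15 | (3S)-5-(4,5-dimethoxy-7-methylnaphthalen-1-yl)-6,8-dimethoxy-3-methyl-1,2,3,4-tetrahydroisoquinoline | COc1cc(OC)c(-c2ccc(OC)c3c(OC)cc(C)cc23)c2c1CN[C@@H](C)C2 | target

Total step count: 7
Longest linear sequence: 5 steps (steps 1, 2, 3, 6, 7)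

Steps most likely to fail

Step 5. Face discrimination may be incomplete for an alkene as small as propene, part of the insertion may run with reversed regiochemistry, and C–H metalation next to the bromine may be slow enough for a Lossen-type rearrangement of the hydroxamate to compete. The fallback sets out from 11 and comes back at 13. The annulation with propene is run with the achiral catalyst [Cp*RhCl2]2 and CsOAc in MeOH at rt (or with the bulkier [(1,3-tBu2C5H3)RhCl2]2 to enforce the 3-methyl regiochemistry). This should give racemic 5-bromo-6,8-dimethoxy-3-methyl-3,4-dihydroisoquinolin-1(2H)-one F1. The enantiomers are then separated by preparative chromatography on a chiral stationary phase, which gives 13, while the (3R)-lactam F2 is set aside. Stereocontrol thus moves from the catalyst to a resolution, and both bonds are still formed in one operation.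

Step 1. The regiochemistry of the aryne cycloaddition may erode, with the bridgehead methoxy group ending distal to the aryl methoxy group, and diisopropylamide may capture the aryne. The fallback sets out from 1 and comes back at 7; each positional relation is fixed by a directed step.
- Lithiation of 1 with LDA at −78 °C and trapping of the 2-lithio species with diethylcarbamoyl chloride before LiBr is lost should give 2-bromo-N,N-diethyl-6-methoxy-4-methylbenzamide F3.
- Stille coupling with allyltributylstannane (Pd(PPh3)4, toluene, 100 °C) should give 2-allyl-N,N-diethyl-6-methoxy-4-methylbenzamide F4.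
- LDA in THF should close the ortho-allyl benzamide by anionic annulation, with loss of diethylamine, to 8-methoxy-6-methylnaphthalen-1-ol F5.
- NBS in MeCN at low temperature should brominate para to the free hydroxyl group, on the ring without the methyl group, to give 4-bromo-8-methoxy-6-methylnaphthalen-1-ol F6.
- MeI and K2CO3 in DMF should give 1-bromo-4,5-dimethoxy-7-methylnaphthalene F7.
- Miyaura borylation (B2pin2, PdCl2(dppf), KOAc, dioxane) then gives 7.

Step 6. Transmetalation at the doubly ortho-substituted bromide may be slow, and the electron-rich naphthyl boronate may undergo protodeboronation. The fallback sets out from 7 and 8 and comes back at 14; it moves the coupling to the stage where the bromide is flanked by only one substituent.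
- Suzuki coupling of 7 with the free acid 8 (Pd(OAc)2, SPhos, K3PO4, toluene/H2O) should give 5-(4,5-dimethoxy-7-methylnaphthalen-1-yl)-2,4-dimethoxybenzoic acid F8.
- Oxalyl chloride should give 5-(4,5-dimethoxy-7-methylnaphthalen-1-yl)-2,4-dimethoxybenzoyl chloride F9, which is not isolated.
- Acylation of 9 under K2CO3 should give 5-(4,5-dimethoxy-7-methylnaphthalen-1-yl)-2,4-dimethoxy-N-(pivaloyloxy)benzamide F10.
- The rhodium-catalysed annulation with propene 12 under the conditions of step 5 then closes the lactam next to the axis and gives 14.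

Further compounds
F1 | step 5 | racemic 5-bromo-6,8-dimethoxy-3-methyl-3,4-dihydroisoquinolin-1(2H)-one | COc1cc(OC)c(Br)c2c1C(=O)NC(C)C2
F2 | step 5 | (3R)-5-bromo-6,8-dimethoxy-3-methyl-3,4-dihydroisoquinolin-1(2H)-one | COc1cc(OC)c(Br)c2c1C(=O)N[C@H](C)C2
F3 | step 1 | 2-bromo-N,N-diethyl-6-methoxy-4-methylbenzamide | COc1cc(C)cc(Br)c1C(=O)N(CC)CC
F4 | step 1 | 2-allyl-N,N-diethyl-6-methoxy-4-methylbenzamide | COc1cc(C)cc(CC=C)c1C(=O)N(CC)CC
F5 | step 1 | 8-methoxy-6-methylnaphthalen-1-ol | COc1cc(C)cc2cccc(O)c12
F6 | step 1 | 4-bromo-8-methoxy-6-methylnaphthalen-1-ol | COc1cc(C)cc2c(Br)ccc(O)c12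
F7 | step 1 | 1-bromo-4,5-dimethoxy-7-methylnaphthalene | COc1cc(C)cc2c(Br)ccc(OC)c12
F8 | step 6 | 5-(4,5-dimethoxy-7-methylnaphthalen-1-yl)-2,4-dimethoxybenzoic acid | COc1cc(OC)c(C(=O)O)cc1-c1ccc(OC)c2c(OC)cc(C)cc12
F9 | step 6 | 5-(4,5-dimethoxy-7-methylnaphthalen-1-yl)-2,4-dimethoxybenzoyl chloride | COc1cc(OC)c(C(Cl)=O)cc1-c1ccc(OC)c2c(OC)cc(C)cc12
F10 | step 6 | 5-(4,5-dimethoxy-7-methylnaphthalen-1-yl)-2,4-dimethoxy-N-(pivaloyloxy)benzamide | COc1cc(OC)c(C(=O)NOC(=O)C(C)(C)C)cc1-c1ccc(OC)c2c(OC)cc(C)cc12
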